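(The earlier runs and the new flask come from a simulation with constants of no real substance, noise included.)

Two questions stand for each of two flasks, winter and autumn: which species holds the most substrate at the end, and how much.

| flask | substrate | partner | temperature | remark | time |
|---|---|---|---|---|---|
| zeta | 0.070 M | 1.5 equiv | 35 °C | run made earlier |  |
| beta | 0.11 M | 1.5 equiv | 50 °C | run made earlier |  |
| alpha | 0.050 M | 3 equiv | 35 °C | run made earlier |  |
| winter | 0.050 M | 1.50 equiv | 40 °C |  | 5.0 min |
| autumn | 0.050 M | 1.50 equiv | 60 °C |  | 5.0 min |

| run | time / min | substrate / % | open intermediate / % | homo product / % | target / % | isomer of the product / % |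
|---|---|---|---|---|---|---|
| zeta | 0.333 | 76 | 13 | 1 | 7 | 1 |
| zeta | 1.00 | 44 | 7 | 5 | 18 | 22 |
| zeta | 2.00 | 20 | 4 | 9 | 20 | 49 |
| zeta | 3.00 | 8 | 1 | 9 | 24 | 64 |
| zeta | 4.00 | 5 | 0 | 4 | 22 | 69 |
| beta | 0.200 | 49 | 8 | 3 | 27 | 16 |
| beta | 0.667 | 10 | 1 | 5 | 49 | 42 |
| beta | 1.33 | 3 | 3 | 4 | 50 | 45 |
| beta | 2.00 | 0 | 2 | 2 | 52 | 47 |
| beta | 2.50 | 0 | 1 | 4 | 51 | 49 |
| alpha | 0.333 | 77 | 12 | 0 | 9 | 4 |
| alpha | 1.00 | 45 | 2 | 1 | 25 | 27 |
| alpha | 2.00 | 19 | 0 | 4 | 24 | 55 |
| alpha | 3.00 | 7 | 0 | 0 | 22 | 68 |
| alpha | 4.00 | 2 | 0 | 2 | 24 | 74 |

(each reading ± 1.5 percentage points)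

- percent here means substrate units held: one homo product counts as two

- which of these there is most of at the end, counted by the substrate in it, winter (open intermediate / target / homo product / isomer of the product / substrate)
- which of these there is most of at the end, counted by the substrate in it, autumn (open intermediate / target / homo product / isomer of the product / substrate)
- the largest of these amounts at the end, in percent of the substrate charged, winter
- the largest of these amounts at the end, in percent of the substrate charged, autumn

The runs read as a ladder of times. On the first rung stands open intermediate, a small and passing species: zeta reads 13% at 0.333 min and 1% at 3.00 min.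

On the second rung stand target and isomer of the product, with ρ as target over isomer. In alpha, ρ reads 0.324 at 3.00 min and 0.324 at 4.00 min, while substrate still falls from 7% to 2%. So in alpha the pair reads the same ratio while substrate still falls.

The third rung is the substrate lifetime τ, the time to fall by a factor e, read from the first-order fall:

τ(zeta) = 1.18 min, τ(beta) = 0.294 min

Carried geometrically along the temperature, this gives:

τ(winter) = 0.744 min, τ(autumn) = 0.116 min

The top rung is the run time, which is longer than either: 6.72 lifetimes in winter and 43.1 in autumn. So the end of each flask should show the end ratio, and ρ is the number to watch.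

Zeta and alpha differ in partner, 1.5 equiv against 3 equiv, and in substrate, 0.070 M against 0.050 M, yet their last readings give ρ of 0.319 and 0.324. That is the look of thermodynamic control. Pooling the last readings gives ρ at each temperature, and their quotient is the temperature gain G:

ρ(35 °C) = 0.322, ρ(50 °C) = 1.07, G = 3.34

Beta also differs from zeta and alpha in substrate, at 0.11 M, and G takes that difference as having no effect on ρ. By these readings, the majority passes from isomer to target between these temperatures. Interpolating and extrapolating by G gives:

ρ(winter) = 0.481, ρ(autumn) = 2.40

Taking off homo product at 4%, as in zeta's last reading, this reckoning gives isomer at 64.8% in winter and target at 67.7% in autumn.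

The forecast gives isomer of the product at 63% for winter and target at 61% for autumn, with the words “Target is stable once formed.” The two agree on the species, but this reckoning stands higher for autumn.

Winter ends with isomer of the product at 64.5%, and autumn with target at 67.9%.

    substrate → open intermediate (k = 0.0233 /s, Ea = 80.0 kJ/mol)
    partner → second intermediate (k = 0.0191 /s, Ea = 95.0 kJ/mol)
    open intermediate + second intermediate → target (k = 6.70 /M/s, Ea = 55.0 kJ/mol)
    2 open intermediate → homo product (k = 0.669 /M/s, Ea = 39.0 kJ/mol)
    target ⇌ isomer of the product (K = 2.19, k = 0.0765 /s, Ea = 92.0 kJ/mol, ΔH = −71.0 kJ/mol)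
    (constants at 40 °C)

In winter, the half-life of target by its forward step to isomer alone is 0.15 min, shorter than the run time of 5.0 min. Autumn's end ratio is 2.35, against ρ = 2.40 from G. For the repeat of winter at 55 °C, G gives ρ = 1.61. That flask ends with target at 59.1% and isomer at 37.2%, a ratio of 1.59.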